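A small charge of substrate, 0.30 M, passes through the intermediate and leaves it by one of two captures, so I began from the balance of that charge.

common to all: substrate 0.30 M; first nucleophile 0.600 M; second nucleophile 0.450 M; time 10 min
- north: at 110 °C until 5.0 min, from then on at 80 °C
- south-west: temperature 80 °C
- south-east: temperature 110 °C

    substrate → intermediate (k1 = 0.0085 s⁻¹, Ea1 = 103 kJ mol⁻¹)
    first nucleophile + intermediate → target (k2 = 0.045 M⁻¹ s⁻¹, Ea2 = 72.0 kJ mol⁻¹)
    second nucleophile + intermediate → other capture product (k3 = 0.039 M⁻¹ s⁻¹, Ea3 = 76.0 kJ mol⁻¹)
    first nucleophile + target ⇌ idle adduct, settled at all times (K4 = 1.1 M⁻¹, ΔH4 = 9.00 kJ mol⁻¹)
    second nucleophile + target → over-reaction product (k5 = 1.5 × 10⁻⁴ M⁻¹ s⁻¹, Ea5 = 97.0 kJ mol⁻¹)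
    first nucleophile → decomposed reagent (k6 = 0.0014 s⁻¹, Ea6 = 109 kJ mol⁻¹)
    (constants at 80 °C)

- target is meant together with its idle adduct
- at 80 °C the constants are as listed, elsewhere as the activation energies and enthalpies make them

- the flask that comes out highest in amount of target, in percent of the substrate charged, or "all alike" when all lie within 1.5 percentage points (north / south-west / south-east / all alike)
- target at the end, in percent of the substrate charged, north
- target at the end, in percent of the substrate charged, south-west
- target at the end, in percent of the substrate charged, south-east

Target made is that charge times the part of the intermediate taken by first nucleophile. At full charges in south-west, that part was 60.6%. But first nucleophile decomposes while substrate waits. I put the typical capture at the lifetime of substrate plus that of the intermediate, 140 s. I reckoned that decomposition alone left 82.2% of first nucleophile by then, and the part fell to 55.8%. I call this the capture share: the capture rate of first nucleophile over both capture rates, at the typical moment of capture. What capture itself draws from either nucleophile I left out of it. Over-reaction for the remaining time, with second nucleophile held at its charge, brought my figure for south-west to 54.1%.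

At 110 °C, substrate loss sped up by a factor of 15.6, decomposition by 18.3, over-reaction by 13.3, and the captures by 6.8 and 7.6. The typical capture moved to 10.7 s, far earlier than the cooling of north, so north and south-east share one capture. I reckoned that decomposition left 76.0%, and the hot share came to 51.3%, lower than my share for south-west. Over-reaction then put my figures at 29.9% for south-east and 38.4% for north.

I took the weak link to be second nucleophile held at its charge. Capture consumes it, and by the capture shares I reckoned 67.5% of its charge left after the hot capture and 70.6% in south-west. Reforged, my numbers were south-west 54.6%, north 42.2% and south-east 35.6%, with south-west highest.

The forecast said south-west, with 53% there, 39% in north and 33% in south-east, holding that at the higher temperature “that nucleophile decomposes on the same timescale as the capture, costing selectivity”. Mine lay above it in each flask.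

The flasks gave south-west highest, as forecast, with 52.5% against 41.4% in north and 35.7% in south-east. South-west held 45.5% of other capture product, beside the 44.2% its capture share leaves. The neighbouring south-west flask, charged with 0.24 M of first nucleophile, takes the same reckoning: typical capture at 153 s, share 33.2%, so 66.8% for other capture product and 32.6% of target. That flask held 67.2% of other capture product and 30.6% of target.

The numbers of this flask are assumed; the result is computed.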